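# Total synthesis proposal for CNP0525404.1 (compound 25) by a rhodium-catalysed allenic Pauson–Khand bicyclisation

Atom labels used throughout: seven-membered ring C1 (hemiketal carbon), C2 (CHOH), C3 (C=O), C4 (C–OH), C5 (=C), C6 (CHMe), C7 (CH); five-membered ring C4, C5, C8 (=CH), C9 (C=O), C10 (CMe2); C11 is the CH2 between C7 and the pyrone.

## Analysis of the target

Compound 25 is tetracyclic: a 5,6-dimethyl-2-pyranone is fused to a dihydropyran, the dihydropyran is trans-fused across C1–C7 to a cycloheptane, and the cycloheptane shares C4–C5 with a 4-hydroxycyclopent-2-enone. It has five stereocentres, 1S,2R,4R,6R,7R in the labels above. The C1 hydroxyl is axial on the pyran and anti to H7, the C2 hydroxyl is trans to it, the C4 hydroxyl is cis to the C1 hydroxyl and trans to the C2 hydroxyl, and the C6 methyl is trans to C11. The hemiketal can open to a 2-hydroxy-1,3-diketone in which C2 and C7 become enolisable, C3/C4 is a tertiary α-ketol (acyloin shift), C4–C10–C9 is a β-hydroxy ketone (retro-aldol), and the pyranone does not tolerate hydride reagents or hard nucleophiles. The difficulty is the unbroken C1–C4 oxidation pattern on a seven-membered ring squeezed between two fused rings, next to the quaternary C10, with most stereocentres adjacent to carbonyl groups. The strategy rests on the five-membered ring: the C9 carbonyl lies between C8–H and the gem-dimethyl C10 and spans the C4–C5 fusion. That is the pattern left when a terminal alkyne (C5≡C8), CO and the far double bond (C4=C10) of a 1,1-dimethylallene are joined. The near allene double bond then survives as C3=C4, exactly where the ketone and the tertiary hydroxyl are needed.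

## Retrosynthetic reasoning

**25 from 24.** The hemiketal and the C2 hydroxyl are unmasked last, from a C1 methyl ketal and a C2 silyl ether. The C–O bonds are the only ones cut. Keeping C1 as a ketal until the end means the open 1,3-dicarbonyl form never exists while C2 and C7 are being handled. The forward step must cleave both groups under acid mild enough to leave the α-ketol untouched.

**24 from 23 from 22.** The C3 ketone and C4 hydroxyl are traced to the C3=C4 alkene of dienone 22 by syn-dihydroxylation and oxidation of the only secondary carbinol. C3=C4 is the γ,δ-bond of the dienone and thus the more electron-rich alkene. The C2 silyl ether and the C6 methyl sit on the face that must stay free, so the reagent is steered to the face that gives the 4R carbinol.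

**22 from 20 and 21.** This is the key disconnection: C4–C5, C8–C9 and C9–C10 are cut, which removes both carbocycles at once and leaves allene-yne 20 and carbon monoxide 21. Cutting here and nowhere else is justified because the three bonds are formed by one catalytic event that creates no stereocentre. C1, C2, C6 and C7 can therefore be set beforehand on a rigid pyranopyranone and carried through unchanged. The forward reaction must engage the far allene double bond and insert CO faster than the metallacycle loses a β-hydrogen.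

**20 from 19, 18, 17, and 17 from 15 and 16.** The allene is taken back to tertiary propargylic carbonate 19 by SN2′ delivery of hydride from palladium (C3–H formed, C10–O cut). A palladium/formate reduction is chosen because the pyranone would not survive an aluminium hydride. Diol 17 comes from aldehyde 15 and alkynol 16 by cutting C2–C3. The forward addition must set C2, which the C1 methoxy group can direct by chelation.

**15 from 14, 13, and 13 from 9 and 11.** The C2 aldehyde comes from carbinol 14. The ketal C1–O bonds are cut to give hemiketal 13, and C1–C2 is cut to give Weinreb amide 9 and stannane 11 (made from 10). The ketal is closed under equilibrating conditions, so C1 follows C7: methoxy axial, both carbon substituents equatorial.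

**9 from 8, 7 and 6.** The alkyne carbon C8 is removed by a one-carbon homologation of aldehyde 8, which comes from alcohol 7, the ring-opened form of lactone 6. During these base-mediated steps C1 is an amide, so C7 next to it stays configurationally secure.

**6 from 3 and 4, and 3 from 1.** The C11–pyrone bond is cut to give methylene lactone 3 and pyrone 4; the forward step is a Michael addition. C7 must not be set by protonation in an open chain, where C6 would give no useful bias. In the five-membered lactone, C7 is α to the carbonyl and equilibrates to the trans relationship with the C6 methyl, which is the required 6R,7R arrangement. C11 is introduced by α-methylenation of lactone 1, which supplies C6.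

## Alternatives that were turned down

**Alternative 1:** The disconnection is C2–C3 and C4–C5, with the seven-membered ring drawn from a pyranone (C1, C2, C5, C6, C7) and a tethered vinylene carbonate (C3, C4). In the forward step, an amine base converts acetoxypyranone A2 into an oxidopyrylium, which adds across the carbonate alkene to give the oxygen-bridged cycloadduct A1.
- For it: two rings, two C–C bonds and three stereocentres (C2, C4, C5) arise in one metal-free step, with the C2 and C4 oxygens already in place. On stereocentre creation it is stronger than the chosen route, whose key step creates none.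
- Against it: the bond to C4 must be made at an oxygenated carbon next to quaternary C10. A1 also lacks the C6 methyl, so C6 and C7 have to be set afterwards by conjugate addition and protonation. The ether bridge must be opened by β-elimination to give C5=C8, the carbonate removed with selective oxidation at C3, and the 4-methoxypyranone demethylated and closed to the hemiketal in the presence of the finished tricarbonyl array.
- Comparison: many more operations follow the key step than the three needed here. The chosen route offers C6, C7 and the pyran ketal secured before the key step.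

**Alternative 2:** The disconnection is C1–C2 alone. In the forward step, LiN(SiMe3)2 forms the C2 enolate of the α-silyloxy ketone in enol lactone A4; it attacks the lactone carbonyl C1, and the tetrahedral alkoxide is itself the hemiketal A3.
- For it: it is the most convergent plan and ends one deprotection from 25. On endgame length it is clearly stronger than the chosen route.
- Against it: the closure is a seven-membered Claisen-type acylation by a hindered enolate flanked by quaternary C4. C1 and C2 are both formed with no evident control, and C2 lies in a latent 1,3-dicarbonyl that can equilibrate by retro-Claisen opening. The strong base also meets H7 (α to an activated enol lactone, so elimination of the pyranolate is possible), the γ-hydrogen at C6 of the cyclopentenone, and the tertiary α-ketol ether. A4 further requires a separate synthesis of a cyclopentenone carrying the C4 carbinol in the correct relation to C6 and C7 across an acyclic bond.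
- Comparison: the chosen route closes both carbocycles under neutral conditions with every stereocentre non-enolisable.

**Alternative 3:** The disconnection is C9–C10 alone. In the forward step, mild acid ionises the dimethylcarbinol in A6; the pentadienyl cation closes by conrotatory 4π electrocyclisation and loses a proton to give cyclopentadiene A5, which would then take up dioxygen across C4 and C9.
- For it: the 4-hydroxy-enone (C4–OH and C9=O) is installed in one oxygenation, without an osmium step on a dienone. On this point it is stronger than the chosen route.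
- Against it: the key step forms one bond and one ring, so the seven-membered ring with its C2 and C3 oxygens must be built beforehand. The cation is generated beside an acid-labile C1 ketal and an allylic C3 ether. Proton loss must occur from C9 and not from a methyl group. About five further steps follow (oxygenation, peroxide rearrangement, ether cleavage, oxidation, deprotection).
- Comparison: the chosen route makes three bonds and two rings at once and leaves C3=C4 ready for a two-step oxidation.

Key step: step 14

## Assumptions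

- Compounds 1 and 10 are taken as catalogue compounds. Compound 1 is otherwise one step from 4-methylfuran-2(5H)-one by copper hydride asymmetric conjugate reduction.
- Compounds 11–13 carry the 1-ethoxyethyl group as a mixture of epimers at its acetal carbon. The group is removed in step 8.

## Route

Step 1
Reactants: 1 (R)-4-methyldihydrofuran-2(3H)-one
Product: 3 (R)-4-methyl-3-methylidenedihydrofuran-2(3H)-one, via sodium formyl-lactone enolate 2 (not isolated)
Conditions: NaH, HCO2Et, Et2O, 0 °C to rt; then (CH2O)n, THF, 65 °C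
Reagents that add atoms: formaldehyde (as paraformaldehyde), C=O; ethyl formate, CCOC=O (its formyl carbon is carried in 2 only)
Why: Claisen formylation at the only enolisable carbon (C7) gives enolate 2; aldol addition to formaldehyde, formyl transfer and loss of formate leave the exocyclic C7=C11 double bond (α-methylenation of a γ-lactone). C6 is not deprotonated, so its configuration is carried through.

Step 2
Reactants: 3 (R)-4-methyl-3-methylidenedihydrofuran-2(3H)-one; 4 4-hydroxy-5,6-dimethyl-2H-pyran-2-one
Product: 6 (3R,4R)-3-[(4-hydroxy-5,6-dimethyl-2-oxo-2H-pyran-3-yl)methyl]-4-methyldihydrofuran-2(3H)-one, via cis-lactone epimer 5 (not isolated)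
Conditions: DBU (1.5 equiv), MeCN, 60 °C
Reagents that add atoms: none
Why: Michael addition of C3 of the vinylogous acid 4 to the α-methylene lactone forms the C11–pyrone bond. Protonation at C7 is unselective, but the lactone α-centre epimerises under the same base, and the 3,4-trans isomer, with both substituents pseudo-equatorial, should dominate at equilibrium; C7 is thus set by thermodynamic control from the C6 methyl.

Step 3
Reactants: 6 (3R,4R)-3-[(4-hydroxy-5,6-dimethyl-2-oxo-2H-pyran-3-yl)methyl]-4-methyldihydrofuran-2(3H)-one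
Product: 7 (2R,3R)-4-hydroxy-2-[(4-hydroxy-5,6-dimethyl-2-oxo-2H-pyran-3-yl)methyl]-N-methoxy-N,3-dimethylbutanamide
Conditions: MeNHOMe·HCl, AlMe3, CH2Cl2, 0 °C to rt; aq. potassium sodium tartrate; used crude
Reagents that add atoms: N,O-dimethylhydroxylamine hydrochloride, CNOC.Cl
Why: Weinreb aminolysis of the γ-lactone with the aluminium amide opens the ring at C1 without enolising C7. The acidic pyrone hydroxyl is held as its aluminium salt, which also shields the pyranone carbonyl.

Step 4
Reactants: 7 (2R,3R)-4-hydroxy-2-[(4-hydroxy-5,6-dimethyl-2-oxo-2H-pyran-3-yl)methyl]-N-methoxy-N,3-dimethylbutanamide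
Product: 8 (2R,3R)-2-[(4-hydroxy-5,6-dimethyl-2-oxo-2H-pyran-3-yl)methyl]-N-methoxy-N,3-dimethyl-4-oxobutanamide
Conditions: Dess–Martin periodinane, NaHCO3, CH2Cl2, 0 °C
Reagents that add atoms: none
Why: Dess–Martin oxidation of the primary C5 alcohol, run at once so that 7 cannot relactonise. The buffered, non-basic medium leaves the α-methyl aldehyde centre C6 untouched.

Step 5
Reactants: 8 (2R,3R)-2-[(4-hydroxy-5,6-dimethyl-2-oxo-2H-pyran-3-yl)methyl]-N-methoxy-N,3-dimethyl-4-oxobutanamide
Product: 9 (2R,3R)-2-[(4-hydroxy-5,6-dimethyl-2-oxo-2H-pyran-3-yl)methyl]-N-methoxy-N,3-dimethylpent-4-ynamide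
Conditions: dimethyl (1-diazo-2-oxopropyl)phosphonate, K2CO3 (excess), MeOH, 0 °C to rt
Reagents that add atoms: dimethyl (1-diazo-2-oxopropyl)phosphonate, CC(=O)C(=[N+]=[N-])P(=O)(OC)OC
Why: Seyferth–Gilbert homologation in its Ohira–Bestmann form converts the C5 aldehyde into the terminal alkyne C5≡C8. α-Methyl aldehydes normally pass through without epimerisation, and C7 is α to an amide only.

Step 6
Reactants: 10 (tributylstannyl)methanol
Product: 11 tributyl[(1-ethoxyethoxy)methyl]stannane
Conditions: ethyl vinyl ether, PPTS (cat.), CH2Cl2, 0 °C to rt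
Reagents that add atoms: ethyl vinyl ether, C=COCC
Why: Acid-catalysed addition of the alcohol to the vinyl ether gives the acetal-protected hydroxymethyl stannane, the standard precursor of an α-alkoxymethyllithium.

Step 7
Reactants: 9 (2R,3R)-2-[(4-hydroxy-5,6-dimethyl-2-oxo-2H-pyran-3-yl)methyl]-N-methoxy-N,3-dimethylpent-4-ynamide; 11 tributyl[(1-ethoxyethoxy)methyl]stannane
Product: 13 (3R)-3-[(2R)-but-3-yn-2-yl]-2-[(1-ethoxyethoxy)methyl]-2-hydroxy-7,8-dimethyl-3,4-dihydro-2H,5H-pyrano[4,3-b]pyran-5-one (anomer mixture), via open-chain ketone 12 (not isolated)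
Conditions: 11, n-BuLi, THF, −78 °C; then 9 pre-treated with LiN(SiMe3)2 (2 equiv), −78 to −40 °C; aq. NH4Cl
Reagents that add atoms: none
Why: Tin–lithium exchange gives the α-alkoxymethyllithium, which adds once to the Weinreb amide (stable chelated adduct) to form C1–C2. On work-up ketone 12 is captured by the pyrone hydroxyl as the six-membered hemiketal 13, so C7 spends little time α to a free ketone.

Step 8
Reactants: 13 (3R)-3-[(2R)-but-3-yn-2-yl]-2-[(1-ethoxyethoxy)methyl]-2-hydroxy-7,8-dimethyl-3,4-dihydro-2H,5H-pyrano[4,3-b]pyran-5-one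
Product: 14 (2S,3R)-3-[(2R)-but-3-yn-2-yl]-2-(hydroxymethyl)-2-methoxy-7,8-dimethyl-3,4-dihydro-2H,5H-pyrano[4,3-b]pyran-5-one
Conditions: CSA (0.1 equiv), MeOH, 3 Å MS, rt
Reagents that add atoms: methanol, CO
Why: Acid-catalysed ketalisation through the cyclic oxocarbenium ion, with transacetalisation of the ethoxyethyl group in the same flask. C1 is set under equilibrating conditions: the methoxy group goes axial (anomeric effect, axial attack) and the C2 and C6 carbon substituents stay equatorial, which is the 1S configuration relative to C7.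

Step 9
Reactants: 14 (2S,3R)-3-[(2R)-but-3-yn-2-yl]-2-(hydroxymethyl)-2-methoxy-7,8-dimethyl-3,4-dihydro-2H,5H-pyrano[4,3-b]pyran-5-one
Product: 15 (2S,3R)-3-[(2R)-but-3-yn-2-yl]-2-methoxy-7,8-dimethyl-5-oxo-3,4-dihydro-2H,5H-pyrano[4,3-b]pyran-2-carbaldehyde
Conditions: Dess–Martin periodinane, NaHCO3, CH2Cl2, rt
Reagents that add atoms: none
Why: Dess–Martin oxidation of a primary alcohol on a quaternary carbon; the aldehyde has no α-hydrogen and cannot epimerise or enolise.

Step 10
Reactants: 15 (2S,3R)-3-[(2R)-but-3-yn-2-yl]-2-methoxy-7,8-dimethyl-5-oxo-3,4-dihydro-2H,5H-pyrano[4,3-b]pyran-2-carbaldehyde; 16 2-methylbut-3-yn-2-ol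
Product: 17 (2S,3R)-3-[(2R)-but-3-yn-2-yl]-2-[(1R)-1,4-dihydroxy-4-methylpent-2-yn-1-yl]-2-methoxy-7,8-dimethyl-3,4-dihydro-2H,5H-pyrano[4,3-b]pyran-5-one
Conditions: 16, EtMgBr (2 equiv per 16), THF, 0 °C to rt; then 15, MgBr2·OEt2, CH2Cl2–THF, −78 to −20 °C; aq. NH4Cl
Reagents that add atoms: none
Why: Chelation-controlled addition of an alkynylmagnesium reagent to an α-alkoxy aldehyde. Magnesium bridges the aldehyde oxygen and the C1 methoxy group, and the acetylide enters from the ring-oxygen flank, away from C7 and its branched substituent, which gives 2R; a polar Felkin–Anh arrangement with the C1–O(ring) bond anti to the nucleophile predicts the same sense. The alkynyl Grignard is too weakly basic to exchange with the substrate's own terminal alkyne at these temperatures.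

Step 11
Reactants: 17 (2S,3R)-3-[(2R)-but-3-yn-2-yl]-2-[(1R)-1,4-dihydroxy-4-methylpent-2-yn-1-yl]-2-methoxy-7,8-dimethyl-3,4-dihydro-2H,5H-pyrano[4,3-b]pyran-5-one
Product: 18 (2S,3R)-3-[(2R)-but-3-yn-2-yl]-2-[(1R)-1-(tert-butyldimethylsilyloxy)-4-hydroxy-4-methylpent-2-yn-1-yl]-2-methoxy-7,8-dimethyl-3,4-dihydro-2H,5H-pyrano[4,3-b]pyran-5-one
Conditions: TBSCl, imidazole, DMAP (cat.), DMF, 40 °C
Reagents that add atoms: tert-butyldimethylsilyl chloride, CC(C)(C)[Si](C)(C)Cl
Why: Silylation with the chloride and imidazole takes the secondary propargylic hydroxyl and leaves the tertiary one, which does not react under these conditions.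

Step 12
Reactants: 18 (2S,3R)-3-[(2R)-but-3-yn-2-yl]-2-[(1R)-1-(tert-butyldimethylsilyloxy)-4-hydroxy-4-methylpent-2-yn-1-yl]-2-methoxy-7,8-dimethyl-3,4-dihydro-2H,5H-pyrano[4,3-b]pyran-5-one
Product: 19 (2S,3R)-3-[(2R)-but-3-yn-2-yl]-2-[(1R)-1-(tert-butyldimethylsilyloxy)-4-(methoxycarbonyloxy)-4-methylpent-2-yn-1-yl]-2-methoxy-7,8-dimethyl-3,4-dihydro-2H,5H-pyrano[4,3-b]pyran-5-one
Conditions: LiN(SiMe3)2 (1.05 equiv), THF, −78 °C; ClCO2Me, −78 to 0 °C
Reagents that add atoms: methyl chloroformate, COC(=O)Cl
Why: The hydroxyl is by far the most acidic site, so one equivalent of amide base gives the tertiary alkoxide only, and this is acylated to the carbonate (standard for tertiary propargylic alcohols).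

Step 13
Reactants: 19 (2S,3R)-3-[(2R)-but-3-yn-2-yl]-2-[(1R)-1-(tert-butyldimethylsilyloxy)-4-(methoxycarbonyloxy)-4-methylpent-2-yn-1-yl]-2-methoxy-7,8-dimethyl-3,4-dihydro-2H,5H-pyrano[4,3-b]pyran-5-one
Product: 20 (2S,3R)-3-[(2R)-but-3-yn-2-yl]-2-[(1R)-1-(tert-butyldimethylsilyloxy)-4-methylpenta-2,3-dien-1-yl]-2-methoxy-7,8-dimethyl-3,4-dihydro-2H,5H-pyrano[4,3-b]pyran-5-one
Conditions: Pd2(dba)3·CHCl3 (2.5 mol%), n-Bu3P (10 mol%), HCO2NH4, THF, rt to 40 °C
Reagents that add atoms: none
Why: Palladium-catalysed formate hydrogenolysis of a propargylic carbonate (Tsuji–Mandai). Zerovalent palladium ionises the tertiary carbonate with SN2′ transposition to an allenylpalladium species bound at C3; formate exchange, decarboxylation and C–H reductive elimination give the 1,1-dimethylallene. The conditions are neutral and spare the pyranone; the allene is achiral, so no stereocentre is at stake.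

Step 14
Reactants: 20 (2S,3R)-3-[(2R)-but-3-yn-2-yl]-2-[(1R)-1-(tert-butyldimethylsilyloxy)-4-methylpenta-2,3-dien-1-yl]-2-methoxy-7,8-dimethyl-3,4-dihydro-2H,5H-pyrano[4,3-b]pyran-5-one; 21 carbon monoxide
Product: 22 (1S,2R,6R,7R)-dienone methyl ketal: tetracycle with C1 OMe, C2 OTBS, C3=C4, C5=C8, C9=O, C10 Me2 and C6 Me (atom labels as above)
Conditions: [Rh(CO)2Cl]2 (5 mol%), CO (1 atm), toluene, 90 °C
Reagents that add atoms: none
Why: The monovalent rhodium carbonyl binds the terminal alkyne (C5≡C8) and the far π-bond (C4=C10) of the allene, and oxidative cyclisation gives a trivalent rhodacyclopentene in which C4–C5 is formed. That C–C bond formation closes the seven-membered ring (C1 to C7) and leaves the near π-bond as C3=C4. Insertion of CO 21 into a rhodium–carbon bond and reductive elimination then form C8–C9 and C9–C10, closing the five-membered ring as the enone. The closest known reaction type is the rhodium-catalysed allenic Pauson–Khand reaction of allene-ynes with a four-atom tether, which gives bicyclo[5.3.0] 4-alkylidenecyclopentenones. No stereocentre is created; C1, C2, C6 and C7 are non-enolisable spectators. Two selectivities are needed. The far π-bond must react in preference to the near one, which rhodium (unlike Mo(CO)6) and the four-atom tether (C6, C7, C1, C2) favour. Carbonylation must also outrun β-hydride loss from the C10 methyl groups, which the CO atmosphere should ensure. The pyran holds the two arms trans-diequatorial and gauche on C1 and C7, and the quaternary C1 adds a Thorpe–Ingold bias toward closure.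

Step 15
Reactants: 22 (1S,2R,6R,7R)-dienone methyl ketal
Product: 23 (1S,2R,3R,4R,6R,7R)-3,4-diol: as 22 with C3 H(OH) and C4 OH in place of C3=C4
Conditions: OsO4 (10 mol%), NMO, acetone–H2O, 0 °C to rt
Reagents that add atoms: N-methylmorpholine N-oxide, C[N+]1([O-])CCOCC1; water, O
Why: Upjohn syn-dihydroxylation at the γ,δ-alkene C3=C4, the more electron-rich double bond of the dienone; the enone C5=C8 and the pyranone are deactivated. The osmium reagent should approach anti to the adjacent C2 silyl ether (and to the C6 methyl on the same face), which places the C4 hydroxyl cis to the C1 oxygen and gives 4R.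

Step 16
Reactants: 23 (1S,2R,3R,4R,6R,7R)-3,4-diol
Product: 24 (1S,2R,4R,6R,7R)-α-hydroxy ketone: as 23 with C3=O
Conditions: Dess–Martin periodinane, NaHCO3, CH2Cl2, 0 °C to rt
Reagents that add atoms: none
Why: Dess–Martin oxidation of the only secondary carbinol; the tertiary C4 hydroxyl cannot be oxidised, and the buffered, base-free medium avoids diol cleavage, epimerisation at C2 and acyloin shift.

Step 17
Reactants: 24 (1S,2R,4R,6R,7R)-α-hydroxy ketone
Product: 25 CNP0525404.1 (target; 1S,2R,4R,6R,7R)
Conditions: HF (48% aq.), MeCN–H2O, 0 °C to rt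
Reagents that add atoms: water, O
Why: Aqueous HF cleaves the silyl ether and hydrolyses the mixed methyl ketal through the cyclic oxocarbenium ion; water adds axially, so the hemiketal keeps the anomerically preferred configuration that the ketal already had. The medium is acidic but not strongly so, which limits time in the ring-opened form and α-ketol rearrangement.

## Compound list

1 | (R)-4-methyldihydrofuran-2(3H)-one | O=C1C[C@@H](C)CO1 | starting material
2 | sodium [(4R)-4-methyl-2-oxooxolan-3-ylidene]methanolate | [Na+].[O-]C=C1C(=O)OC[C@@H]1C | intermediate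
3 | (R)-4-methyl-3-methylidenedihydrofuran-2(3H)-one | C=C1C(=O)OC[C@@H]1C | intermediate
4 | 4-hydroxy-5,6-dimethyl-2H-pyran-2-one | Cc1oc(=O)cc(O)c1C | starting material
5 | (3S,4R)-3-[(4-hydroxy-5,6-dimethyl-2-oxo-2H-pyran-3-yl)methyl]-4-methyldihydrofuran-2(3H)-one (cis) | Cc1oc(=O)c(C[C@@H]2C(=O)OC[C@@H]2C)c(O)c1C | intermediate
6 | (3R,4R)-3-[(4-hydroxy-5,6-dimethyl-2-oxo-2H-pyran-3-yl)methyl]-4-methyldihydrofuran-2(3H)-one (trans) | Cc1oc(=O)c(C[C@H]2C(=O)OC[C@@H]2C)c(O)c1C | intermediate
7 | (2R,3R)-4-hydroxy-2-[(4-hydroxy-5,6-dimethyl-2-oxo-2H-pyran-3-yl)methyl]-N-methoxy-N,3-dimethylbutanamide | Cc1oc(=O)c(C[C@H]([C@@H](C)CO)C(=O)N(C)OC)c(O)c1C | intermediate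
8 | (2R,3R)-2-[(4-hydroxy-5,6-dimethyl-2-oxo-2H-pyran-3-yl)methyl]-N-methoxy-N,3-dimethyl-4-oxobutanamide | Cc1oc(=O)c(C[C@H]([C@@H](C)C=O)C(=O)N(C)OC)c(O)c1C | intermediate
9 | (2R,3R)-2-[(4-hydroxy-5,6-dimethyl-2-oxo-2H-pyran-3-yl)methyl]-N-methoxy-N,3-dimethylpent-4-ynamide | Cc1oc(=O)c(C[C@H]([C@@H](C)C#C)C(=O)N(C)OC)c(O)c1C | intermediate
10 | (tributylstannyl)methanol | CCCC[Sn](CCCC)(CCCC)CO | starting material
11 | tributyl[(1-ethoxyethoxy)methyl]stannane | CCCC[Sn](CCCC)(CCCC)COC(C)OCC | intermediate
12 | (3R,4R)-1-(1-ethoxyethoxy)-3-[(4-hydroxy-5,6-dimethyl-2-oxo-2H-pyran-3-yl)methyl]-4-methylhex-5-yn-2-one | Cc1oc(=O)c(C[C@H]([C@@H](C)C#C)C(=O)COC(C)OCC)c(O)c1C | intermediate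
13 | (3R)-3-[(2R)-but-3-yn-2-yl]-2-[(1-ethoxyethoxy)methyl]-2-hydroxy-7,8-dimethyl-3,4-dihydro-2H,5H-pyrano[4,3-b]pyran-5-one | Cc1oc(=O)c2c(c1C)OC(O)(COC(C)OCC)[C@H](C2)[C@@H](C)C#C | intermediate
14 | (2S,3R)-3-[(2R)-but-3-yn-2-yl]-2-(hydroxymethyl)-2-methoxy-7,8-dimethyl-3,4-dihydro-2H,5H-pyrano[4,3-b]pyran-5-one | Cc1oc(=O)c2c(c1C)O[C@](OC)(CO)[C@H](C2)[C@@H](C)C#C | intermediate
15 | (2S,3R)-3-[(2R)-but-3-yn-2-yl]-2-methoxy-7,8-dimethyl-5-oxo-3,4-dihydro-2H,5H-pyrano[4,3-b]pyran-2-carbaldehyde | Cc1oc(=O)c2c(c1C)O[C@](OC)(C=O)[C@H](C2)[C@@H](C)C#C | intermediate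
16 | 2-methylbut-3-yn-2-ol | CC(C)(O)C#C | starting material
17 | (2S,3R)-3-[(2R)-but-3-yn-2-yl]-2-[(1R)-1,4-dihydroxy-4-methylpent-2-yn-1-yl]-2-methoxy-7,8-dimethyl-3,4-dihydro-2H,5H-pyrano[4,3-b]pyran-5-one | Cc1oc(=O)c2c(c1C)O[C@](OC)([C@H](O)C#CC(C)(C)O)[C@H](C2)[C@@H](C)C#C | intermediate
18 | (2S,3R)-3-[(2R)-but-3-yn-2-yl]-2-[(1R)-1-(tert-butyldimethylsilyloxy)-4-hydroxy-4-methylpent-2-yn-1-yl]-2-methoxy-7,8-dimethyl-3,4-dihydro-2H,5H-pyrano[4,3-b]pyran-5-one | Cc1oc(=O)c2c(c1C)O[C@](OC)([C@H](O[Si](C)(C)C(C)(C)C)C#CC(C)(C)O)[C@H](C2)[C@@H](C)C#C | intermediate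
19 | (2S,3R)-3-[(2R)-but-3-yn-2-yl]-2-[(1R)-1-(tert-butyldimethylsilyloxy)-4-(methoxycarbonyloxy)-4-methylpent-2-yn-1-yl]-2-methoxy-7,8-dimethyl-3,4-dihydro-2H,5H-pyrano[4,3-b]pyran-5-one | Cc1oc(=O)c2c(c1C)O[C@](OC)([C@H](O[Si](C)(C)C(C)(C)C)C#CC(C)(C)OC(=O)OC)[C@H](C2)[C@@H](C)C#C | intermediate
20 | (2S,3R)-3-[(2R)-but-3-yn-2-yl]-2-[(1R)-1-(tert-butyldimethylsilyloxy)-4-methylpenta-2,3-dien-1-yl]-2-methoxy-7,8-dimethyl-3,4-dihydro-2H,5H-pyrano[4,3-b]pyran-5-one (allene-yne) | Cc1oc(=O)c2c(c1C)O[C@](OC)([C@H](O[Si](C)(C)C(C)(C)C)C=C=C(C)C)[C@H](C2)[C@@H](C)C#C | intermediate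
21 | carbon monoxide | [C-]#[O+] | starting material
22 | (1S,2R,6R,7R)-dienone methyl ketal (C1 OMe, C2 OTBS, C3=C4, C5=C8, C9=O) | Cc1oc(=O)c2c(c1C)O[C@]1(OC)[C@H](O[Si](C)(C)C(C)(C)C)C=C3C(=CC(=O)C3(C)C)[C@H](C)[C@H]1C2 | intermediate
23 | (1S,2R,3R,4R,6R,7R)-3,4-diol of 22 | Cc1oc(=O)c2c(c1C)O[C@]1(OC)[C@H](O[Si](C)(C)C(C)(C)C)[C@@H](O)[C@@]3(O)C(=CC(=O)C3(C)C)[C@H](C)[C@H]1C2 | intermediate
24 | (1S,2R,4R,6R,7R)-C3 ketone, C4 carbinol, C1 methyl ketal, C2 silyl ether | Cc1oc(=O)c2c(c1C)O[C@]1(OC)[C@H](O[Si](C)(C)C(C)(C)C)C(=O)[C@@]3(O)C(=CC(=O)C3(C)C)[C@H](C)[C@H]1C2 | intermediate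
25 | CNP0525404.1 | Cc1oc(=O)c2c(c1C)O[C@]1(O)[C@H](O)C(=O)[C@@]3(O)C(=CC(=O)C3(C)C)[C@H](C)[C@H]1C2 | target

## Step count and least certain steps

Total step count: 17. Longest linear sequence: 16 (steps 1–5 and 7–17; step 6 is a one-step branch).

**Step 14 (key step).** The rhodacycle may lose a β-hydrogen from a C10 methyl group and divert to a cycloisomerised cross-conjugated triene, and the terminal alkyne may oligomerise at rhodium before cyclising. Fallback, changing the alkyne partner and not the catalyst settings: from 20, C-silylation of the terminal alkyne (Zn(OTf)2, Et3N, Me3SiOTf) gives the silyl-capped allene-yne F1. The same carbonylative bicyclisation on this internal silylalkyne, the best-behaved alkyne class for this reaction, gives the α-silyl dienone F2, and protodesilylation (KF, DMSO–H2O) returns to 22.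

**Step 2.** Base may move the exocyclic double bond of 3 into the ring before addition, which would also erase C6, and equilibration at C7 may stop short of a useful trans preference. Fallback, replacing thermodynamic by kinetic control: from 4, O-methylation (Me2SO4, K2CO3, acetone) gives 4-methoxy-5,6-dimethyl-2H-pyran-2-one F3, and bromomethylation at C3 ((CH2O)n, HBr, AcOH) gives 3-(bromomethyl)-4-methoxy-5,6-dimethyl-2H-pyran-2-one F4. The lithium enolate of 1 (LiN(i-Pr)2, THF, −78 °C) is alkylated by F4 on the face away from the C6 methyl to give the trans lactone methyl ether F5. LiI in pyridine cleaves the vinylogous methyl ester and returns to 6.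

**Step 10.** Facial selectivity at the aldehyde may be poor, because the chelate with the C1 methoxy group has to compete with coordination to the ring oxygen. Fallback, reagent control in place of substrate control: from 17 as a C2 epimer mixture, Dess–Martin oxidation gives the ynone F6, and transfer hydrogenation with RuCl(p-cymene)[(S,S)-TsDPEN] or its enantiomer, whichever delivers hydride to the required face, in HCO2H–Et3N returns to 17.

**Step 13.** Hydride may be delivered without transposition, giving an alkyne, and the palladium hydride may begin to reduce or couple the terminal alkyne. Fallback, bringing in the allene as a nucleophile: from 15, addition of 1-lithio-3-methylbuta-1,2-diene (3-methylbuta-1,2-diene, n-BuLi, THF, −78 °C, aldehyde added to excess reagent) gives the allenyl carbinol F7 through the same C1-methoxy-directed face. Silylation (TBSOTf, 2,6-lutidine) returns to 20.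

**Step 15.** Osmylation may be slow at the hindered trisubstituted alkene, and the axial C1 methoxy group may erode the preference for the face anti to the silyl ether. Fallback, hydrogen-bond-directed delivery in place of steric control: from 22, mild hydrolysis of the methyl ketal (PPTS, acetone–H2O) gives the hemiketal F8. Its C1 hydroxyl, on the required face and homoallylic to C3=C4, directs stoichiometric OsO4·TMEDA (CH2Cl2, −78 °C) to give the triol silyl ether F9. Dess–Martin oxidation gives the ketone F10, and HF·pyridine desilylation arrives at 25.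

## Further compounds

F1 | step 14 | (2S,3R)-2-[(1R)-1-(tert-butyldimethylsilyloxy)-4-methylpenta-2,3-dien-1-yl]-2-methoxy-7,8-dimethyl-3-[(2R)-4-(trimethylsilyl)but-3-yn-2-yl]-3,4-dihydro-2H,5H-pyrano[4,3-b]pyran-5-one | Cc1oc(=O)c2c(c1C)O[C@](OC)([C@H](O[Si](C)(C)C(C)(C)C)C=C=C(C)C)[C@H](C2)[C@@H](C)C#C[Si](C)(C)C
F2 | step 14 | C8-trimethylsilyl derivative of dienone 22 | Cc1oc(=O)c2c(c1C)O[C@]1(OC)[C@H](O[Si](C)(C)C(C)(C)C)C=C3C(=C([Si](C)(C)C)C(=O)C3(C)C)[C@H](C)[C@H]1C2
F3 | step 2 | 4-methoxy-5,6-dimethyl-2H-pyran-2-one | COc1cc(=O)oc(C)c1C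
F4 | step 2 | 3-(bromomethyl)-4-methoxy-5,6-dimethyl-2H-pyran-2-one | COc1c(CBr)c(=O)oc(C)c1C
F5 | step 2 | (3R,4R)-3-[(4-methoxy-5,6-dimethyl-2-oxo-2H-pyran-3-yl)methyl]-4-methyldihydrofuran-2(3H)-one | COc1c(C[C@H]2C(=O)OC[C@@H]2C)c(=O)oc(C)c1C
F6 | step 10 | (2S,3R)-3-[(2R)-but-3-yn-2-yl]-2-(4-hydroxy-4-methylpent-2-ynoyl)-2-methoxy-7,8-dimethyl-3,4-dihydro-2H,5H-pyrano[4,3-b]pyran-5-one | Cc1oc(=O)c2c(c1C)O[C@](OC)(C(=O)C#CC(C)(C)O)[C@H](C2)[C@@H](C)C#C
F7 | step 13 | (2S,3R)-3-[(2R)-but-3-yn-2-yl]-2-[(1R)-1-hydroxy-4-methylpenta-2,3-dien-1-yl]-2-methoxy-7,8-dimethyl-3,4-dihydro-2H,5H-pyrano[4,3-b]pyran-5-one | Cc1oc(=O)c2c(c1C)O[C@](OC)([C@H](O)C=C=C(C)C)[C@H](C2)[C@@H](C)C#C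
F8 | step 15 | C1 hemiketal of dienone 22 (C2 silyl ether kept) | Cc1oc(=O)c2c(c1C)O[C@]1(O)[C@H](O[Si](C)(C)C(C)(C)C)C=C3C(=CC(=O)C3(C)C)[C@H](C)[C@H]1C2
F9 | step 15 | C1 hemiketal 3,4-diol, C2 silyl ether | Cc1oc(=O)c2c(c1C)O[C@]1(O)[C@H](O[Si](C)(C)C(C)(C)C)[C@@H](O)[C@@]3(O)C(=CC(=O)C3(C)C)[C@H](C)[C@H]1C2
F10 | step 15 | C2 tert-butyldimethylsilyl ether of 25 | Cc1oc(=O)c2c(c1C)O[C@]1(O)[C@H](O[Si](C)(C)C(C)(C)C)C(=O)[C@@]3(O)C(=CC(=O)C3(C)C)[C@H](C)[C@H]1C2
A1 | alternative 1 | oxygen-bridged tricyclic cycloadduct (cyclic carbonate, silyl ether, 4-methoxypyranone) | COc1c(C)c(C)oc(=O)c1CC1=C[C@]2(O[C@H]3C1=O)C[C@@H](O[Si](C)(C)C(C)(C)C)C(C)(C)[C@@]2(OC(=O)O4)[C@@H]34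
A2 | alternative 1 | acetoxypyranone carrying the tethered vinylene carbonate | COc1c(C)c(C)oc(=O)c1CC1=CC(OC(C)=O)(C[C@@H](O[Si](C)(C)C(C)(C)C)C(C)(C)C2=COC(=O)O2)OCC1=O
A3 | alternative 2 | bis-silyl ether of the target hemiketal | Cc1oc(=O)c2c(c1C)O[C@]1(O)[C@H](O[Si](C)(C)C(C)(C)C)C(=O)[C@@]3(O[Si](CC)(CC)CC)C(=CC(=O)C3(C)C)[C@H](C)[C@H]1C2
A4 | alternative 2 | enol lactone carrying the silyloxyacetyl cyclopentenone | Cc1oc(=O)c2c(c1C)OC(=O)[C@H](C2)[C@@H](C)C3=CC(=O)C(C)(C)[C@@]3(O[Si](CC)(CC)CC)C(=O)CO[Si](C)(C)C(C)(C)C
A5 | alternative 3 | ring-fused 5,5-dimethylcyclopentadiene | Cc1oc(=O)c2c(c1C)O[C@]1(OC)[C@H](O[Si](C)(C)C(C)(C)C)[C@H](OCc4ccc(OC)cc4)C3=C(C=CC3(C)C)[C@H](C)[C@H]1C2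
A6 | alternative 3 | dienyl dimethylcarbinol | Cc1oc(=O)c2c(c1C)O[C@]1(OC)[C@H](O[Si](C)(C)C(C)(C)C)[C@H](OCc4ccc(OC)cc4)C(C(C)(C)O)=C(C=C)[C@H](C)[C@H]1C2
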